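## Structural features

The target 27 is a 3,4-dihydroisocoumarin: a benzene ring (ring A) fused through C4a and C8a to a six-membered lactone (ring B: C1, O2, C3, C4). Ring A carries free phenols at C6 and C8, the latter beside the lactone carbonyl. C3 carries an unbranched eleven-carbon chain whose C10' bears a methoxy group. There are two stereocentres, C3 (R) and C10' (S), separated by nine methylene groups, so neither can influence the other and each must be set independently. The fragile points are the lactone (opened by base), the electron-rich resorcinol (sensitive to oxidants and electrophiles) and the aliphatic methyl ether, which must survive unmasking of the phenols; this rules out Lewis-acid dealkylation and favours benzyl ethers. The real difficulties are the regiochemistry of the 1,2,3,5-tetrasubstituted arene, where the carboxyl carbon sits between an oxygen and a carbon substituent, and the C3 carbinol centre, whose ketone precursor has a methylene group on each side. The key step uses the fact that C4a and C8a are adjacent carbons of ring A bearing C4 and C1, with O8 on the carbon next to C8a: this is the pattern produced when a 3-alkoxyaryne takes up the two halves of a malonate.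

## Logic of the disconnections

27 to 26: the O6–H and O8–H bonds are replaced by O–benzyl bonds. Free phenols would interfere with the fluoride, base and organometallic steps, and benzyl groups leave by hydrogenolysis, which touches neither the aliphatic methyl ether nor the lactone. Nothing is simplified structurally; the demand is a neutral last step that does not cleave the C3–O bond, which is homobenzylic and not benzylic.

26 to 24 (through 25): the lactone C1–O2 bond is cut and the C3–H bond is replaced by a C3=O double bond. This removes ring B and the only ring stereocentre, and lets C3 be set late by reduction. The demand is face-selective hydride delivery to a ketone flanked by two methylene groups, for which an enzyme is chosen, followed by lactonisation by acyl substitution so that C3 keeps its configuration.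

24 to 13 plus 21 (through 22 and 23): the C4–C3 bond is cut. C4 of 13 is benzylic and α to an anhydride carbonyl, and C3 is the acyl carbon of 21, so the bond forms with natural polarity. The gain is convergence: the aromatic half and the chain with its stereocentre are made separately and joined late. The cost is one carbon, the non-aryl carbonyl of 13, lost as carbon dioxide after it has served as activator. The demand is C- over O-acylation and a hydrolysis and decarboxylation mild enough for benzyl ethers.

13 to 12 to 11: the anhydride C–O bond and then the two ester O–methyl bonds are restored. These are functional-group changes that lead back to what the key step delivers. The demand is saponification of a benzoate with two ortho substituents.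

11 to 8 plus 9 (through 10): the C4a–C4 and C8a–C1 bonds are cut together. Both carbon substituents of ring A come from 9 in one operation, and the oxygenation pattern is bought with the arene. The gain is a reduction to a symmetrical phenol derivative and a three-carbon diester. The demands are regiocontrol by the benzyloxy group beside the triple bond of 10, and closure of the aryl anion onto an ester faster than its protonation.

8 to 6 to 2 to 1 (through 7, 5, 4 and 3): the O–S bond of the triflate, the C2–Si bond and the carbamate C–O bond are cut in turn. 1 is symmetrical, so both positions ortho to its hydroxyl are the same, and the carbamate is the strongest director on the ring. The demand is a lithiation that spares the benzylic C–H bonds of the ethers.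

21 to 20 to 18 to 17 to 14 plus 15 (through 19 and 16): the C–Cl bond, the terminal C=C bond (one carbon excised), the O–methyl bond and the C3–C4 bond of 17 are cut in turn. The (S) centre is bought in 15, and the terminal alkene is a masked carboxyl that tolerates Grignard chemistry. The demands are attack at the unsubstituted epoxide carbon and an oxidative cleavage that leaves the ether alone.

## Other disconnections considered

Alternative 1: The cut runs through ring A at the C4a–C8a bond, so that the arene is unfolded into an open-chain tricarbonyl array held on a dioxinone, A2.
- Forward key step: a tertiary amine would enolise A2, the dioxinone C5 carbon would add to the distal ketone, and dehydration and enolisation would give the benzodioxinone A1. Removal of the silyl ether would then let the C3 oxygen attack the dioxinone carbonyl, closing ring B, freeing O8 and leading to 27 with no phenol protecting group.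
- In its favour: the substitution pattern of ring A is written into the chain, so no regiochemical question arises. This is better than the chosen plan, which relies on a directing effect. The C3 centre is made in an acyclic β-oxygenated carbonyl fragment, where aldol, allylation or β-keto ester hydrogenation are dependable; this is also better than a reduction between two methylene groups. The end game after aromatisation is shorter.
- Against it here: A2 combines three carbonyl groups with a β-silyloxy group, so premature cyclisation to pyrones and β-elimination under the amine are likely competing processes. Its assembly by acylation of a dioxinone enolate is linear and places both stereocentres in one long sequence.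
- Comparison: on mechanism the two plans are equals, each an understood anionic cascade. On structure the alternative is the better for regiochemistry and protecting groups. On step economy the chosen plan should be shorter in its longest line, since its arene is reached in four steps from a bought phenol and the chain is joined late.

Alternative 2: The cut removes O2 from ring B (the C1–O2 and O2–C3 bonds) and contracts the lactone to the cyclopentanone of A4.
- Forward key step: a peracid would add to the ketone of A4 and the secondary carbon C2 would migrate to oxygen with retention in a Baeyer–Villiger oxidation, giving the diacetate A3. The acetyl groups would then be removed to reach 27.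
- In its favour: C3 is created as a carbon stereocentre next to a ketone, where asymmetric alkylation or hydrogenation of an alkylidene precursor are mature methods. This is better than the chosen reduction, provided the centre survives. The migration is stereospecific, and fewer steps follow the key step.
- Against it here: two groups can migrate, C2 and the aryl carbon C7a, and migration of C7a would put the oxygen on ring A. The acetates weaken the aryl group, but the bias is less secure than that of the aryne addition. The stereocentre of A4 is α to an aryl ketone and enolisable, so loss of configuration is a risk the chosen plan does not have, since its C3 centre is never α to a carbonyl. The acetates must be cleaved without opening the lactone, where benzyl hydrogenolysis is the cleaner operation.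
- Comparison: on mechanism the chosen plan stands on firmer ground. On stereocontrol at C3 the alternative is the better. Step economy is about equal, because A4 itself needs a ring closure onto the dioxygenated arene and an asymmetric step.

Alternative 3: The cut is at the C5–C4a and C8–C8a bonds, dividing ring A into a four-carbon diene A7 and the two alkyne carbons of the ynoate A6.
- Forward key step: heating A7 with A6 would give a cyclohexadiene by Diels–Alder addition. This would aromatise on mild acid by loss of the methoxy group and of the aryl silyl groups to give the resorcylate A5. Cleavage of the secondary silyl ether and lactonisation would then lead to 27.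
- In its favour: it is the most convergent construction of the arene, and both phenols are unprotected from the start, which is better than the chosen plan. The C3 centre can come from the chiral pool by opening an enantiopure epoxide with an alkynyl nucleophile, which is better than an enzymatic screen. Regiochemistry follows from the polarity of the diene and is the equal of the aryne directing effect in reliability.
- Against it here: ynoates with an alkyl group on the β-carbon are sluggish dienophiles and A7 is thermally and hydrolytically fragile, so the temperature needed works against the diene. A6 must carry both stereocentres and its epoxide precursor is not commercial, so the chain synthesis is longer than the four steps to 21.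
- Comparison: on structure the plans are comparable. On mechanism both are understood, but the chosen key step runs at room temperature. On step economy the alternative is the better after the key step (two steps against five) and the worse before it.

Key step: step 4

Remark on the chemistry (assumption): the ketoreductase of step 12 is taken from a commercial enzyme panel containing enzymes of both facial preferences, and the one that delivers hydride to the Si face of the ketone of 24 is chosen by a small screen.

## Route

Step 1
Reactants: 1 3,5-bis(benzyloxy)phenol
Product: 2 3,5-bis(benzyloxy)phenyl N-isopropylcarbamate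
Conditions: i-PrNCO, Et3N (cat.), CH2Cl2, rt
Reagents that add atoms: isopropyl isocyanate, CC(C)N=C=O
Why: Base-catalysed addition of the phenol O–H across the isocyanate (carbamoylation) should be clean; the secondary carbamate is the strongest ortho director on the ring and can later be removed without acid or fluoride.

Step 2
Reactants: 2 3,5-bis(benzyloxy)phenyl N-isopropylcarbamate
Product: 6 3,5-bis(benzyloxy)-2-(trimethylsilyl)phenyl N-isopropylcarbamate, via N-silyl carbamate 3 (not isolated), via aryllithium 4 (not isolated), via N-silyl arylsilane 5 (not isolated)
Conditions: TBSOTf, TMEDA, Et2O, 0 °C to rt; n-BuLi, TMEDA, −78 °C; TMSCl, −78 °C to rt; aq. NaHSO4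
Reagents that add atoms: chlorotrimethylsilane, C[Si](C)(C)Cl
Why: Directed ortho-metalation: silylation of the N–H in the flask masks the acidic proton, the O-carbamate then directs lithiation to C2, which lies between the carbamate and a benzyloxy oxygen (C2 and C6 are equivalent), and TMSCl traps the aryllithium. At −78 °C the anionic Fries shift and deprotonation of the benzylic ether positions should be slower than ring lithiation; aqueous acid removes the N-silyl group.

Step 3
Reactants: 6 3,5-bis(benzyloxy)-2-(trimethylsilyl)phenyl N-isopropylcarbamate
Product: 8 3,5-bis(benzyloxy)-2-(trimethylsilyl)phenyl trifluoromethanesulfonate, via silylphenol 7 (not isolated)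
Conditions: DBU, Et2NH, MeCN, 40 °C; then PhNTf2, rt
Reagents that add atoms: N-phenylbis(trifluoromethanesulfonimide), O=S(=O)(N(c1ccccc1)S(=O)(=O)C(F)(F)F)C(F)(F)F
Why: DBU removes the carbamate N–H, E1cB loss of isopropyl isocyanate (trapped by Et2NH as a urea) frees the phenoxide, and PhNTf2 triflates it in the same pot. The conditions are free of acid and fluoride, so the aryl C–Si bond should survive.

Step 4
Reactants: 8 3,5-bis(benzyloxy)-2-(trimethylsilyl)phenyl trifluoromethanesulfonate; 9 dimethyl malonate
Product: 11 methyl 2,4-bis(benzyloxy)-6-(2-methoxy-2-oxoethyl)benzoate, via aryne 10 (not isolated)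
Conditions: 9 (1.5 equiv), KF, 18-crown-6, THF, 0 °C to rt
Reagents that add atoms: none
Why: Fluoride attacks silicon of 8 and the resulting aryl anion expels triflate to give aryne 10, while fluoride (and later the product enolate) deprotonates 9. The malonate carbanion adds to the aryne carbon remote from the neighbouring benzyloxy group (future C4a), because that is the more electrophilic end of the distorted triple bond and the negative charge then develops on the carbon beside the inductively withdrawing oxygen (future C8a). This aryl anion attacks one ester carbonyl in a 4-exo-trig closure to a benzocyclobutenoxide, whose C–C bond then breaks in a retro-aldol sense, leaving the ester carbon on C8a and an ester enolate at C4 that is protonated by a further molecule of 9, so the base is regenerated. The net result is insertion of the aryne into a C–C σ-bond of the malonate; the closest known reaction type is the fluoride-induced acyl-alkylation of arynes by β-dicarbonyl compounds, which is known for malonic esters and for 3-alkoxyarynes. No ring remains in the product (the four-membered ring is transient) and no stereocentre is formed. The selectivity needed is regiochemical and is secured by the benzyloxy substituent beside the triple bond of 10; ring closure must also outrun protonation of the aryl anion, which is why THF replaces the C–H acidic acetonitrile and 9 is kept to a small excess.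

Step 5
Reactants: 11 methyl 2,4-bis(benzyloxy)-6-(2-methoxy-2-oxoethyl)benzoate
Product: 12 2,4-bis(benzyloxy)-6-(carboxymethyl)benzoic acid
Conditions: KOH, EtOH–H2O, reflux; then aq. HCl
Reagents that add atoms: potassium hydroxide, [K+].[OH-]
Why: Saponification: the unhindered aliphatic ester should go first, and its carboxylate can assist cleavage of the hindered benzoate through the six-membered anhydride. Benzyl ethers are inert to hydroxide.

Step 6
Reactants: 12 2,4-bis(benzyloxy)-6-(carboxymethyl)benzoic acid
Product: 13 6,8-bis(benzyloxy)isochromane-1,3-dione
Conditions: Ac2O, toluene, 80 °C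
Reagents that add atoms: none
Why: Cyclodehydration of the 1,5-diacid to the six-membered anhydride by acyl exchange with acetic anhydride; this makes the C4 methylene acidic enough for acylation under amine bases.

Step 7
Reactants: 14 10-bromodec-1-ene; 15 (S)-propylene oxide
Product: 17 (S)-tridec-12-en-2-ol, via Grignard reagent 16 (not isolated)
Conditions: Mg, THF, rt to 40 °C; then 15, CuI (10 mol%), THF, −30 to 0 °C; aq. NH4Cl
Reagents that add atoms: none
Why: Grignard formation followed by CuI-catalysed SN2 opening of the terminal epoxide at its unsubstituted carbon. The stereocentre of 15 is not a reacting centre, so its (S) configuration is carried unchanged into 17.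

Step 8
Reactants: 17 (S)-tridec-12-en-2-ol
Product: 18 (S)-12-methoxytridec-1-ene
Conditions: NaH, MeI, THF, 0 °C to rt
Reagents that add atoms: iodomethane, CI
Why: Williamson ether synthesis; alkylation occurs on oxygen, so the C–O bond at the stereocentre is not broken and the (S) configuration is kept.

Step 9
Reactants: 18 (S)-12-methoxytridec-1-ene
Product: 20 (S)-11-methoxydodecanoic acid, via aldehyde 19 (not isolated)
Conditions: O3, MeCN–H2O (9:1), 0 °C; then NaClO2, NaH2PO4, rt
Reagents that add atoms: ozone, [O-][O+]=O; sodium chlorite, [Na+].[O-]Cl=O
Why: Ozonolysis in aqueous acetonitrile should give the aldehyde directly, because water intercepts the carbonyl oxide, and Pinnick oxidation in the same pot takes it to the acid, with the hydrogen peroxide from the first stage scavenging hypochlorite. The methoxy stereocentre is remote from the carbonyl and is not affected.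

Step 10
Reactants: 20 (S)-11-methoxydodecanoic acid
Product: 21 (S)-11-methoxydodecanoyl chloride
Conditions: (COCl)2, DMF (cat.), CH2Cl2, 0 °C to rt
Reagents that add atoms: oxalyl chloride, O=C(Cl)C(=O)Cl
Why: DMF-catalysed conversion of the acid to the acid chloride under essentially neutral conditions; the remote methyl ether is inert.

Step 11
Reactants: 13 6,8-bis(benzyloxy)isochromane-1,3-dione; 21 (S)-11-methoxydodecanoyl chloride
Product: 24 2,4-bis(benzyloxy)-6-[(S)-12-methoxy-2-oxotridecyl]benzoic acid, via C-acyl anhydride 22 (not isolated), via keto diacid 23 (not isolated)
Conditions: TMG, Et3N, MeCN, −20 to 0 °C; then 1 M NaOH, rt; then 2 M HCl, 40 °C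
Reagents that add atoms: sodium hydroxide, [Na+].[OH-]
Why: C-acylation of a homophthalic anhydride at C4 by an acid chloride under guanidine and amine bases is a known entry to 3-substituted isocoumarins and their keto acids. Hydroxide then opens the anhydride at the aryl carbonyl, and acidification sets off decarboxylation of the β-keto acid. Working in cold base and warm dilute acid, not in a hot acid melt, should keep the benzyl ethers and stop at the open keto acid.

Step 12
Reactants: 24 2,4-bis(benzyloxy)-6-[(S)-12-methoxy-2-oxotridecyl]benzoic acid
Product: 26 (R)-6,8-bis(benzyloxy)-3-[(S)-10-methoxyundecyl]isochroman-1-one, via hydroxy acid 25 (not isolated)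
Conditions: (R)-selective ketoreductase, NADP+ (cat.), i-PrOH, phosphate buffer pH 7.5, DMSO (10 vol%), 30 °C; then aq. HCl, TsOH·H2O (cat.), toluene, 40 °C
Reagents that add atoms: none
Why: Enzymatic reduction of a ketone, known for 2-(2-oxoalkyl)benzoic acid derivatives: the active site delivers hydride from NADPH to the Si face and so sets C3 as (R). An enzyme is chosen because both carbonyl substituents are methylene groups, which small-molecule catalysts tell apart poorly. Acid then closes the lactone by Fischer esterification at the acyl carbon, so the C3–O bond and its configuration are untouched.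

Step 13
Reactants: 26 (R)-6,8-bis(benzyloxy)-3-[(S)-10-methoxyundecyl]isochroman-1-one
Product: 27 (R)-6,8-dihydroxy-3-[(S)-10-methoxyundecyl]isochroman-1-one
Conditions: H2 (1 atm), 10% Pd/C, EtOAc, rt
Reagents that add atoms: none
Why: Hydrogenolysis of the two benzyl aryl ethers over Pd/C. The lactone C3–O bond is homobenzylic and should not be cleaved, the aliphatic methyl ether is inert, and neither stereocentre is epimerisable under neutral conditions.

## Compound list

1 | 3,5-bis(benzyloxy)phenol | Oc1cc(OCc2ccccc2)cc(OCc2ccccc2)c1 | starting material
2 | 3,5-bis(benzyloxy)phenyl N-isopropylcarbamate | CC(C)NC(=O)Oc1cc(OCc2ccccc2)cc(OCc2ccccc2)c1 | intermediate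
3 | 3,5-bis(benzyloxy)phenyl N-(tert-butyldimethylsilyl)-N-isopropylcarbamate | CC(C)N([Si](C)(C)C(C)(C)C)C(=O)Oc1cc(OCc2ccccc2)cc(OCc2ccccc2)c1 | intermediate
4 | {2,4-bis(benzyloxy)-6-[(N-tert-butyldimethylsilyl-N-isopropylcarbamoyl)oxy]phenyl}lithium | [Li]c1c(OCc2ccccc2)cc(OCc2ccccc2)cc1OC(=O)N(C(C)C)[Si](C)(C)C(C)(C)C | intermediate
5 | 3,5-bis(benzyloxy)-2-(trimethylsilyl)phenyl N-(tert-butyldimethylsilyl)-N-isopropylcarbamate | C[Si](C)(C)c1c(OCc2ccccc2)cc(OCc2ccccc2)cc1OC(=O)N(C(C)C)[Si](C)(C)C(C)(C)C | intermediate
6 | 3,5-bis(benzyloxy)-2-(trimethylsilyl)phenyl N-isopropylcarbamate | C[Si](C)(C)c1c(OCc2ccccc2)cc(OCc2ccccc2)cc1OC(=O)NC(C)C | intermediate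
7 | 3,5-bis(benzyloxy)-2-(trimethylsilyl)phenol | C[Si](C)(C)c1c(O)cc(OCc2ccccc2)cc1OCc2ccccc2 | intermediate
8 | 3,5-bis(benzyloxy)-2-(trimethylsilyl)phenyl trifluoromethanesulfonate | C[Si](C)(C)c1c(OCc2ccccc2)cc(OCc2ccccc2)cc1OS(=O)(=O)C(F)(F)F | intermediate
9 | dimethyl malonate | COC(=O)CC(=O)OC | starting material
10 | 3,5-bis(benzyloxy)benzyne (1,2-didehydro-3,5-bis(benzyloxy)benzene) | C1#CC(OCc2ccccc2)=CC(OCc2ccccc2)=C1 | intermediate
11 | methyl 2,4-bis(benzyloxy)-6-(2-methoxy-2-oxoethyl)benzoate | COC(=O)Cc1cc(OCc2ccccc2)cc(OCc2ccccc2)c1C(=O)OC | intermediate
12 | 2,4-bis(benzyloxy)-6-(carboxymethyl)benzoic acid | OC(=O)Cc1cc(OCc2ccccc2)cc(OCc2ccccc2)c1C(=O)O | intermediate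
13 | 6,8-bis(benzyloxy)isochromane-1,3-dione | O=C1Cc2cc(OCc3ccccc3)cc(OCc3ccccc3)c2C(=O)O1 | intermediate
14 | 10-bromodec-1-ene | C=CCCCCCCCCBr | starting material
15 | (S)-propylene oxide | C[C@H]1CO1 | starting material
16 | dec-9-en-1-ylmagnesium bromide | C=CCCCCCCCC[Mg]Br | intermediate
17 | (S)-tridec-12-en-2-ol | C[C@H](O)CCCCCCCCCC=C | intermediate
18 | (S)-12-methoxytridec-1-ene | CO[C@@H](C)CCCCCCCCCC=C | intermediate
19 | (S)-11-methoxydodecanal | CO[C@@H](C)CCCCCCCCCC=O | intermediate
20 | (S)-11-methoxydodecanoic acid | CO[C@@H](C)CCCCCCCCCC(=O)O | intermediate
21 | (S)-11-methoxydodecanoyl chloride | CO[C@@H](C)CCCCCCCCCC(=O)Cl | intermediate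
22 | 6,8-bis(benzyloxy)-4-[(S)-11-methoxydodecanoyl]isochromane-1,3-dione | CO[C@@H](C)CCCCCCCCCC(=O)C1C(=O)OC(=O)c2c(OCc3ccccc3)cc(OCc3ccccc3)cc12 | intermediate
23 | 2,4-bis(benzyloxy)-6-[(12S)-1-carboxy-12-methoxy-2-oxotridecyl]benzoic acid | CO[C@@H](C)CCCCCCCCCC(=O)C(C(=O)O)c1cc(OCc2ccccc2)cc(OCc2ccccc2)c1C(=O)O | intermediate
24 | 2,4-bis(benzyloxy)-6-[(S)-12-methoxy-2-oxotridecyl]benzoic acid | CO[C@@H](C)CCCCCCCCCC(=O)Cc1cc(OCc2ccccc2)cc(OCc2ccccc2)c1C(=O)O | intermediate
25 | 2,4-bis(benzyloxy)-6-[(2R,12S)-2-hydroxy-12-methoxytridecyl]benzoic acid | CO[C@@H](C)CCCCCCCCC[C@@H](O)Cc1cc(OCc2ccccc2)cc(OCc2ccccc2)c1C(=O)O | intermediate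
26 | (R)-6,8-bis(benzyloxy)-3-[(S)-10-methoxyundecyl]isochroman-1-one | CO[C@@H](C)CCCCCCCCC[C@@H]1Cc2cc(OCc3ccccc3)cc(OCc3ccccc3)c2C(=O)O1 | intermediate
27 | (R)-6,8-dihydroxy-3-[(S)-10-methoxyundecyl]isochroman-1-one | CO[C@@H](C)CCCCCCCCC[C@@H]1Cc2cc(O)cc(O)c2C(=O)O1 | target

## Step count and least certain steps

Total: 13 steps. Longest linear sequence: 9 steps (steps 1 to 6, then 11 to 13). The side-chain branch (steps 7 to 10) joins at step 11.

Step 4 (key step). The most likely failure is protonation of the aryl anion before it closes onto the ester, which would amount to simple arylation of the malonate without insertion; the ester carbonyl is a weaker electrophile than the ketones for which this chemistry is best established. Further arylation of the product enolate by a second aryne, and leakage of the nucleophile to the aryne carbon beside the benzyloxy group, are lesser risks. The fallback builds the homophthalic acid stepwise without an aryne; it sets out from 9 and comes back to the route at 12. Palladium-catalysed arylation of 9 with 1-bromo-3,5-bis(benzyloxy)benzene (Brc1cc(OCc2ccccc2)cc(OCc2ccccc2)c1; Pd(dba)2, P(t-Bu)3, K3PO4, toluene, 70 °C) should give dimethyl 2-[3,5-bis(benzyloxy)phenyl]malonate F1. Krapcho dealkoxycarbonylation (LiCl, wet DMSO, 140 °C) should give methyl 2-[3,5-bis(benzyloxy)phenyl]acetate F2. Vilsmeier–Haack formylation (POCl3, DMF) is expected at the ring position ortho to the side chain and para to a benzyloxy group, giving methyl 2-[3,5-bis(benzyloxy)-2-formylphenyl]acetate F3. Pinnick oxidation should give 2,4-bis(benzyloxy)-6-(2-methoxy-2-oxoethyl)benzoic acid F4, and saponification with KOH gives 12.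

Step 12. Low enzyme activity toward a large lipophilic substrate, or poor facial discrimination because both ketone substituents are methylene groups, may leave the screen without a usable hit. The fallback replaces asymmetric induction by separation and stereoconvergence; it sets out from 24 and comes back at 26. Reduction with NaBH4 in aqueous ethanolic NaOH and acidification should give 26 together with its C3 epimer, (S)-6,8-bis(benzyloxy)-3-[(S)-10-methoxyundecyl]isochroman-1-one F5, without preference. The two would be separated by preparative chromatography on a chiral stationary phase. F5 would be opened with LiOH to 2,4-bis(benzyloxy)-6-[(2S,12S)-2-hydroxy-12-methoxytridecyl]benzoic acid F6, and a Mitsunobu lactonisation (PPh3, DIAD, THF, 0 °C) would close the ring with inversion at the carbinol carbon to give more 26. Elimination toward the styrene is the competing process in that last operation.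

Step 11. O-acylation or base-induced self-condensation of the anhydride may compete with C-acylation. During hydrolysis, cleavage of the new C–C bond in a retro-Claisen sense, or closure to an isocoumarin-4-carboxylic acid that resists decarboxylation, may divert material. The fallback uses the diester enolate as nucleophile instead of the anhydride; it sets out from 11 (with 21) and comes back at 24. Claisen-type acylation of the lithium enolate of 11 (LiHMDS, 2.2 equiv, THF, −78 °C) with 21 should give methyl 2,4-bis(benzyloxy)-6-[(12S)-12-methoxy-1-(methoxycarbonyl)-2-oxotridecyl]benzoate F7. Krapcho dealkoxycarbonylation (LiCl, wet DMSO, 130 °C) should remove the aliphatic ester to give methyl 2,4-bis(benzyloxy)-6-[(S)-12-methoxy-2-oxotridecyl]benzoate F8, and saponification (KOH, aqueous EtOH, reflux) gives 24.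

Step 2. Deprotonation at the benzylic positions of the benzyl ethers followed by Wittig rearrangement, or an anionic Fries shift of the carbamoyl group, may compete with ring lithiation if the temperature rises. The fallback replaces deprotonation by halogen–metal exchange; it sets out from 1 and comes back at 8. Bromination with NBS (CH2Cl2, −78 °C) should give 3,5-bis(benzyloxy)-2-bromophenol F9, with the isomer brominated between the two ether groups as the likely contaminant to be removed. Silylation with HMDS gives [3,5-bis(benzyloxy)-2-bromophenoxy]trimethylsilane F10. Treatment with n-BuLi in THF at −78 °C effects bromine–lithium exchange and retro-Brook migration of silicon from oxygen to carbon, and the resulting phenoxide is trapped with Tf2O to give 8.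

## Further compounds

F1 | step 4 | dimethyl 2-[3,5-bis(benzyloxy)phenyl]malonate | COC(=O)C(C(=O)OC)c1cc(OCc2ccccc2)cc(OCc2ccccc2)c1
F2 | step 4 | methyl 2-[3,5-bis(benzyloxy)phenyl]acetate | COC(=O)Cc1cc(OCc2ccccc2)cc(OCc2ccccc2)c1
F3 | step 4 | methyl 2-[3,5-bis(benzyloxy)-2-formylphenyl]acetate | COC(=O)Cc1cc(OCc2ccccc2)cc(OCc2ccccc2)c1C=O
F4 | step 4 | 2,4-bis(benzyloxy)-6-(2-methoxy-2-oxoethyl)benzoic acid | COC(=O)Cc1cc(OCc2ccccc2)cc(OCc2ccccc2)c1C(=O)O
F5 | step 12 | (S)-6,8-bis(benzyloxy)-3-[(S)-10-methoxyundecyl]isochroman-1-one | CO[C@@H](C)CCCCCCCCC[C@H]1Cc2cc(OCc3ccccc3)cc(OCc3ccccc3)c2C(=O)O1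
F6 | step 12 | 2,4-bis(benzyloxy)-6-[(2S,12S)-2-hydroxy-12-methoxytridecyl]benzoic acid | CO[C@@H](C)CCCCCCCCC[C@H](O)Cc1cc(OCc2ccccc2)cc(OCc2ccccc2)c1C(=O)O
F7 | step 11 | methyl 2,4-bis(benzyloxy)-6-[(12S)-12-methoxy-1-(methoxycarbonyl)-2-oxotridecyl]benzoate | CO[C@@H](C)CCCCCCCCCC(=O)C(C(=O)OC)c1cc(OCc2ccccc2)cc(OCc2ccccc2)c1C(=O)OC
F8 | step 11 | methyl 2,4-bis(benzyloxy)-6-[(S)-12-methoxy-2-oxotridecyl]benzoate | CO[C@@H](C)CCCCCCCCCC(=O)Cc1cc(OCc2ccccc2)cc(OCc2ccccc2)c1C(=O)OC
F9 | step 2 | 3,5-bis(benzyloxy)-2-bromophenol | Oc1cc(OCc2ccccc2)cc(OCc2ccccc2)c1Br
F10 | step 2 | [3,5-bis(benzyloxy)-2-bromophenoxy]trimethylsilane | C[Si](C)(C)Oc1cc(OCc2ccccc2)cc(OCc2ccccc2)c1Br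
A1 | alternative 1 | 7-hydroxy-5-[(2R,12S)-12-methoxy-2-(triethylsilyloxy)tridecyl]-2,2-dimethyl-4H-benzo[d][1,3]dioxin-4-one | CO[C@@H](C)CCCCCCCCC[C@@H](O[Si](CC)(CC)CC)Cc1cc(O)cc2OC(C)(C)OC(=O)c12
A2 | alternative 1 | 6-[(6R,16S)-16-methoxy-2,4-dioxo-6-(triethylsilyloxy)heptadecyl]-2,2-dimethyl-4H-1,3-dioxin-4-one | CO[C@@H](C)CCCCCCCCC[C@@H](O[Si](CC)(CC)CC)CC(=O)CC(=O)CC1=CC(=O)OC(C)(C)O1
A3 | alternative 2 | (R)-6,8-diacetoxy-3-[(S)-10-methoxyundecyl]isochroman-1-one | CO[C@@H](C)CCCCCCCCC[C@@H]1Cc2cc(OC(C)=O)cc(OC(C)=O)c2C(=O)O1
A4 | alternative 2 | (R)-5,7-diacetoxy-2-[(S)-10-methoxyundecyl]indan-1-one | CO[C@@H](C)CCCCCCCCC[C@@H]1Cc2cc(OC(C)=O)cc(OC(C)=O)c2C1=O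
A5 | alternative 3 | methyl 2-[(2R,12S)-2-(tert-butyldimethylsilyloxy)-12-methoxytridecyl]-4,6-dihydroxybenzoate | CO[C@@H](C)CCCCCCCCC[C@@H](O[Si](C)(C)C(C)(C)C)Cc1cc(O)cc(O)c1C(=O)OC
A6 | alternative 3 | methyl (5R,15S)-5-(tert-butyldimethylsilyloxy)-15-methoxyhexadec-2-ynoate | CO[C@@H](C)CCCCCCCCC[C@@H](O[Si](C)(C)C(C)(C)C)CC#CC(=O)OC
A7 | alternative 3 | 1-methoxy-1,3-bis(trimethylsilyloxy)buta-1,3-diene | COC(O[Si](C)(C)C)=CC(=C)O[Si](C)(C)C
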